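Counted as fractions of the electrophile charge, winter holds 2.50 of nucleophile and 0.300 of protic impurity, while autumn and spring differ from winter in their free base.

| flask | electrophile | nucleophile | free base | protic impurity | remark | time |
|---|---|---|---|---|---|---|
| theta | 20 mM | 50 mM | 70 mM | 6 mM | run made earlier |  |
| zeta | 20 mM | 50 mM | 87 mM | 6 mM | run made earlier |  |
| epsilon | 20 mM | 50 mM | 170 mM | 6 mM | run made earlier |  |
| winter | 20 mM | 50.0 mM | 60.0 mM | 6.00 mM |  | 1.0 h |
| autumn | 20 mM | 50.0 mM | 90.0 mM | 6.00 mM |  | 1.0 h |
| spring | 20 mM | 50.0 mM | 140 mM | 6.00 mM |  | 1.0 h |

| run | time / min | electrophile / % | target / % |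
|---|---|---|---|
| theta | 15.0 | 29.6 | 69.3 |
| theta | 30.0 | 13.7 | 84.6 |
| theta | 50.0 | 4.2 | 94.2 |
| theta | 60.0 | 3.5 | 95.6 |
| zeta | 5.00 | 59.9 | 39.2 |
| zeta | 12.0 | 36.9 | 63.3 |
| zeta | 25.0 | 16.3 | 81.1 |
| zeta | 60.0 | 3.8 | 95.2 |
| epsilon | 15.0 | 28.5 | 70.5 |
| epsilon | 30.0 | 13.9 | 87.3 |
| epsilon | 50.0 | 2.9 | 95.9 |
| epsilon | 60.0 | 1.3 | 97.1 |

(standard deviation of a reading: 1 percentage point)

1. part of the electrophile that has reacted at the end, winter
2. part of the electrophile that has reacted at the end, autumn
3. part of the electrophile that has reacted at the end, spring
4. what raising the concentration of free base from its lowest to its highest value here does to the part of the electrophile that has reacted (changes below 5 percentage points count as none) (it falls / it rises / no change)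

- the numbers in the tables scatter by 1 percentage point (one standard deviation)

Follow one molecule of nucleophile: where can it go? It can meet an electrophile or be lost to the protic impurity, and if I let each impurity molecule cost one nucleophile, what remains for the electrophile is the reach: the nucleophile charge less the impurity charge, over the electrophile charge, 2.20 in these recipes.

What does that number tell you? In that reckoning a reach below one is a ceiling on the fraction of electrophile that can react, whereas here it stands above one, so the electrophile is the limiting reagent and the next question is one of time.

Then how far does the clock carry it? The zeta run, with 87 mM of free base, is nearest to autumn and has 3.8% of its electrophile left at 60.0 min, so I commit to about 96.2% reacted for autumn, give or take 1 percentage point; theta gives me 96.5% for winter, and spring should lie between that and the 98.7% of epsilon.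

And the free base? Theta and epsilon differ at that time by 2.2 points of electrophile left, less than the 5 points that counts, so I say no change.

But winter has less free base than any of the earlier runs: where is the weak spot? Its base is still 3.00 of the electrophile charge, and even if the acid set free cost one further nucleophile per electrophile, the reach would fall to 1.10, which is above one but thin.

The forecast gives 97% for winter (range 90% to 99.5%), 97.5% for autumn (95.5% to 99%), 97.5% for spring (95.5% to 99.2%) and no change, and of winter it says: “It should behave the same, though with more uncertainty because this is a mild extrapolation”. For autumn its figure is higher than mine.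

    nucleophile + protic impurity → quenched reagent (k = 1.30 M⁻¹ s⁻¹)
    electrophile + nucleophile → acid set free + target (k = 0.0480 M⁻¹ s⁻¹)
    nucleophile + acid set free ⇌ protonated nucleophile, settled at all times (K = 14000 M⁻¹)
    acid set free + free base ⇌ salt of the base (K = 3800 M⁻¹, k = 2.40 M⁻¹ s⁻¹)

The flasks give 95.9% in winter, 96.6% in autumn and 97.3% in spring, a rise of 1.4 points, which counts as no change. In winter at 1.00 h the protic impurity stands at 0% of its charge and the quenched reagent at 6.00 mM, the subtraction the reach makes. With its reach of 2.20, winter left for 10.0 h gives 100%. The autumn recipe with 12 mM of nucleophile has a reach of 0.300, and after 1.00 h it has 27.1% of its electrophile reacted and 72.9% left.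

The data were generated by integration on assumed constants, and the scatter is random.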